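The data come from a simulation from invented constants, and the scatter is random.

the same everywhere: substrate 0.50 M; free catalyst 2.5 mM

| flask | reagent | remark | time |
|---|---|---|---|
| summer | 0.19 M | run made earlier |  |
| autumn | 1.5 M | run made earlier |  |
| alder | 0.300 M |  | 1.0 h |
| oak | 0.600 M |  | 1.0 h |
| ash | 1.20 M |  | 1.0 h |
| larch | 2.00 M |  | 1.0 h |

| run | time / min | target / % |
|---|---|---|
| summer | 2.00 | 0 |
| summer | 6.00 | 3 |
| summer | 10.0 | 3 |
| summer | 15.0 | 0 |
| summer | 25.0 | 8 |
| summer | 30.0 | 5 |
| autumn | 5.00 | 4 |
| autumn | 10.0 | 6 |
| autumn | 15.0 | 8 |
| autumn | 20.0 | 12 |
| autumn | 25.0 | 18 |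
| autumn | 30.0 | 21 |

(standard deviation of a reading: 2 percentage points)

- the earlier runs were read with a standard deviation of 2 percentage points
- "hardly changes" means that all values lie within two and a half points (for a concentration: within two and a half percent of the largest)

* amount of target at the end, in percent of the substrate charged for alder, oak, ash, larch, in this order
* how that number moves from the first to the last of them (falls, then rises / rises, then falls / falls all the way / hardly changes / rises all the way)

- With a small charge of 2.5 mM free catalyst against 0.50 M substrate, you want a quick number for the target after 1.0 h, and the earlier runs differ in their reagent charge.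
- Adding the last two readings of each run, autumn reads 3.00 times the target of summer on 7.89 times the reagent, so the power of the reagent charge that target follows at a fixed time, which I call the reagent order n (the apparent order), comes to 0.532.
- This n is a reading: each point scatters by 2 percentage points, and the summer values it rests on are 8% and 5%, so I hold it loosely.
- My own reckoning carries the last autumn reading, 21% at 30.0 min, straight on to 1.0 h and scales it by the reagent charge to the power n.
- That gives me 17.8%, 25.8%, 37.3% and 48.9% for alder, oak, ash and larch.
- Your forecast reads 15%, 24%, 32% and 37%, and it rises all the way: “a steady rise with diminishing gains”.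
- My row has the same shape as yours, but my larch stands higher than yours.
- The flasks give 19.8%, 31.2%, 28.4% and 22.5%, so the row rises, then falls.

    substrate + free catalyst → free catalyst + open intermediate (k = 0.570 M⁻¹ s⁻¹)
    free catalyst + open intermediate ⇌ catalyst intermediate (K = 0.950 M⁻¹, k = 2.81 M⁻¹ s⁻¹)
    reagent + catalyst intermediate → free catalyst + target (k = 0.866 M⁻¹ s⁻¹)
    substrate + target → side product (k = 0.0471 M⁻¹ s⁻¹)

- The reagent order, which read 0.532 from the last two readings of the earlier runs, comes at 1.0 h to 0.656 from alder to oak but to −0.456 from ash to larch, which is below zero. In alder at 0.105 h, target is made 1.21 times faster than it is used up, each step taken net. In larch at 1.00 h, target stands at 22.5% beside 77.4% side product, which counts as two in that percentage, with 0% substrate left.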